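**Strategy.** The C40 polyene is disconnected at the C14′–C15′ single bond into a C18 ε-ring trienyne and a C21 dienyl iodide carrying the 5,8-epoxide (dihydrofuran) ring. The key step exploits the trisubstituted C13′(C20′)=C14′ E-alkene flanking that bond, whose trans methyl/H pattern is the retron of syn-methylmetalation of a terminal alkyne: in one pot, Cp2ZrCl2-catalysed addition of Me3Al to the C13′≡C14′ alkyne installs C20′, fixes the 13′E geometry and delivers an alkenylalane that is cross-coupled (Pd2(dba)3/ZnCl2) with the 15′E iodide. The furanoid stereocentres arise from a Sharpless epoxide (C5) relayed to C8 through an anti-SN2′ allenol and AuCl3 cycloisomerisation.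

Key step: step 18

Remark: (R)-(+)-α-ionone 19 is taken as a purchasable, enantiopure starting material that supplies C6′; locants follow carotenoid numbering (unprimed: furanoid half, primed: ε half).

Step 1
Reactants: 1 β-cyclocitral
Product: 2 β-cyclogeraniol
Conditions: NaBH4, MeOH, 0 °C
Reagents that add atoms: none
Why: Borohydride 1,2-reduction of the hindered enal should give the allylic alcohol that directs the epoxidation.

Step 2
Reactants: 2 β-cyclogeraniol
Product: 3 [(1R,6R)-2,2,6-trimethyl-7-oxabicyclo[4.1.0]heptan-1-yl]methanol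
Conditions: Ti(OiPr)4 (10 mol%), D-(−)-diethyl tartrate (12 mol%), t-BuOOH, 4 Å MS, CH2Cl2, −20 °C
Reagents that add atoms: tert-butyl hydroperoxide, CC(C)(C)OO
Why: Katsuki–Sharpless asymmetric epoxidation: the D-(−)-tartrate titanium complex should deliver oxygen to the face of C5=C6 that gives the (1R,6R) epoxide (the facial sense that turns geraniol into its (2R,3R)-epoxide), which sets C5 (5R, kept to the target) and C6.

Step 3
Reactants: 3 epoxy alcohol
Product: 4 (1S,6R)-2,2,6-trimethyl-7-oxabicyclo[4.1.0]heptane-1-carbaldehyde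
Conditions: nPr4N[RuO4] (5 mol%), N-methylmorpholine N-oxide, 4 Å MS, CH2Cl2, rt
Reagents that add atoms: none
Why: Ley–Griffith oxidation is neutral and should leave the tetrasubstituted oxirane closed (the descriptor at C1 changes only through CIP priorities).

Step 4
Reactants: 4 epoxy aldehyde
Product: 5 (1R,6R)-1-ethynyl-2,2,6-trimethyl-7-oxabicyclo[4.1.0]heptane
Conditions: dimethyl (1-diazo-2-oxopropyl)phosphonate, K2CO3, MeOH, 0 °C → rt
Reagents that add atoms: dimethyl (1-diazo-2-oxopropyl)phosphonate, CC(=O)C(=[N+]=[N-])P(=O)(OC)OC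
Why: Seyferth–Gilbert homologation in the Ohira–Bestmann variant; the aldehyde has no α-hydrogen, so neither oxirane stereocentre can epimerise under the mild base.

Step 5
Reactants: 6 but-2-yn-1-ol
Product: 8 (E)-3-iodobut-2-en-1-ol, via alkenylzirconocene 7 (not isolated)
Conditions: Cp2Zr(H)Cl (2.5 equiv), THF, rt → 40 °C; then I2, 0 °C
Reagents that add atoms: iodine, [I][I]
Why: Hydrozirconation–iodination: syn Zr–H addition with zirconium settling on the methyl-bearing carbon after equilibration, then iodinolysis with retention, should give the E-iodide.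

Step 6
Reactants: 5 alkynyl epoxide; 8 (E)-3-iodobut-2-en-1-ol
Product: 9 (2E)-3-methyl-5-[(1R,6R)-2,2,6-trimethyl-7-oxabicyclo[4.1.0]heptan-1-yl]pent-2-en-4-yn-1-ol
Conditions: PdCl2(PPh3)2 (3 mol%), CuI (6 mol%), iPr2NH, THF, rt
Reagents that add atoms: none
Why: Sonogashira coupling proceeds with retention of the E-iodide geometry and the hindered oxirane should survive the mild amine conditions.

Step 7
Reactants: 9 enynyl epoxide
Product: 11 (1R)-2-[(3E)-5-hydroxy-3-methylpenta-1,3-dien-1-ylidene]-1,3,3-trimethylcyclohexan-1-ol (allene axis aS), via bis-silyl ether 10 (not isolated)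
Conditions: CuCl (5 mol%), IPr·HCl (1,3-bis(2,6-diisopropylphenyl)imidazolium chloride, 5 mol%), NaOtBu (12 mol%), (EtO)2MeSiH (3 equiv), toluene, 0 °C → rt; then NaOH, MeOH/H2O
Reagents that add atoms: none
Why: Copper hydride catalysed anti-SN2′ reduction of a propargylic oxirane: hydride should enter C8 on the face opposite the breaking C6–O bond, so the C6=C7=C8 axis forms with C9 on the side of the former epoxide oxygen while C5 keeps its C–O bond and R configuration.

Step 8
Reactants: 11 allenic diol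
Product: 12 (2E)-3-[(2R,7aR)-4,4,7a-trimethyl-2,4,5,6,7,7a-hexahydro-1-benzofuran-2-yl]but-2-en-1-ol
Conditions: AuCl3 (2 mol%), THF, 0 °C → rt, dark
Reagents that add atoms: none
Why: Gold-catalysed 5-endo cycloisomerisation of an α-hydroxyallene to a 2,5-dihydrofuran: the C5 oxygen can reach C8 only within the C5–C6–C7 plane, so the allene axis is transferred to the new C8 stereocentre (8R, C9 cis to C4 and trans to the C5 methyl).

Step 9
Reactants: 12 furanoid allylic alcohol
Product: 13 (2E)-3-[(2R,7aR)-4,4,7a-trimethyl-2,4,5,6,7,7a-hexahydro-1-benzofuran-2-yl]but-2-enal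
Conditions: MnO2, CH2Cl2, rt
Reagents that add atoms: none
Why: Neutral allylic oxidation with MnO2 should not touch the acid-labile doubly allylic ether.

Step 10
Reactants: 13 furanoid enal; 14 triethyl 3-methyl-4-phosphonocrotonate
Product: 15 ethyl (2E,4E,6E)-3-methyl-7-[(2R,7aR)-4,4,7a-trimethyl-2,4,5,6,7,7a-hexahydro-1-benzofuran-2-yl]octa-2,4,6-trienoate
Conditions: 14, n-BuLi, DMPU, THF, −78 °C; then 13, −78 → 0 °C
Reagents that add atoms: none
Why: Vinylogous Horner–Wadsworth–Emmons olefination should form C11=C12 as the E-alkene and, with the lithium/DMPU protocol, deliver the 13E ester predominantly.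

Step 11
Reactants: 15 trienoate
Product: 16 (2E,4E,6E)-3-methyl-7-[(2R,7aR)-4,4,7a-trimethyl-2,4,5,6,7,7a-hexahydro-1-benzofuran-2-yl]octa-2,4,6-trien-1-ol
Conditions: iBu2AlH (2.5 equiv), CH2Cl2, −78 °C; aq. KNaC4H4O6 work-up
Reagents that add atoms: none
Why: Low-temperature 1,2-reduction of the conjugated ester by the aluminium hydride should stop cleanly at the allylic alcohol.

Step 12
Reactants: 16 trienol
Product: 17 (2E,4E,6E)-3-methyl-7-[(2R,7aR)-4,4,7a-trimethyl-2,4,5,6,7,7a-hexahydro-1-benzofuran-2-yl]octa-2,4,6-trienal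
Conditions: MnO2, CH2Cl2, rt, dark
Reagents that add atoms: none
Why: Allylic oxidation with MnO2 under neutral conditions gives the C15 aldehyde without isomerising the polyene.

Step 13
Reactants: 17 trienal
Product: 18 (2R,7aR)-2-[(2E,4E,6E,8E)-9-iodo-6-methylnona-2,4,6,8-tetraen-2-yl]-4,4,7a-trimethyl-2,4,5,6,7,7a-hexahydro-1-benzofuran
Conditions: CrCl2 (6 equiv), CHI3 (2 equiv), THF/1,4-dioxane, 0 °C → rt, dark
Reagents that add atoms: iodoform, [I]C([I])[I]
Why: Takai iodo-olefination adds C15′ through a gem-dichromium species whose anti elimination should favour the 15′E iodide.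

Step 14
Reactants: 19 (R)-α-ionone
Product: 21 (6R)-6-[(1E)-but-1-en-3-yn-1-yl]-1,5,5-trimethylcyclohex-1-ene, via dienyl phosphate 20 (not isolated)
Conditions: LiN(iPr)2 (1.05 equiv), THF, −78 °C; ClP(O)(OEt)2, −78 °C → rt; LiN(iPr)2 (2.3 equiv), −78 °C → rt; aq. NH4Cl
Reagents that add atoms: none
Why: Negishi methyl ketone to alkyne conversion (kinetic α′-enolate, enol phosphate, elimination); deprotonation at the methyl group and not at C6′ should keep the ε-ring stereocentre.

Step 15
Reactants: 22 trans-1,2-dichloroethene (fivefold excess); 23 ethynyltrimethylsilane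
Product: 24 [(3E)-4-chlorobut-3-en-1-yn-1-yl]trimethylsilane
Conditions: Pd(PPh3)4 (2 mol%), CuI (5 mol%), n-BuNH2, Et2O, rt
Reagents that add atoms: none
Why: Sonogashira mono-coupling of the excess dichloroalkene proceeds with retention and gives the E-chloroenyne linchpin for C11′–C14′.

Step 16
Reactants: 21 ε-dienyne; 24 chloroenyne
Product: 26 trimethyl[(3E,5E,7E)-6-methyl-8-[(1R)-2,6,6-trimethylcyclohex-2-en-1-yl]octa-3,5,7-trien-1-yn-1-yl]silane, via alkenylalane 25 (not isolated)
Conditions: Me3Al (2 equiv), Cp2ZrCl2 (20 mol%), (CH2Cl)2, rt; volatiles removed; THF, 24, ZnCl2 (20 mol%), Pd(PtBu3)2 (3 mol%), rt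
Reagents that add atoms: trimethylaluminium, C[Al](C)C
Why: Negishi zirconium-catalysed syn-methylalumination followed by Pd/Zn-catalysed alkenyl–alkenyl coupling with retention at the activated chloroenyne should set 9′E and 11′E in one pot and rehearses the key step.

Step 17
Reactants: 26 silylated trienyne
Product: 27 (6R)-1,5,5-trimethyl-6-[(1E,3E,5E)-3-methylocta-1,3,5-trien-7-yn-1-yl]cyclohex-1-ene
Conditions: K2CO3, MeOH/THF, rt, dark
Reagents that add atoms: none
Why: Methanolysis of the alkynyl C–Si bond under mild carbonate conditions frees the terminal alkyne without touching the triene or C6′.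

Step 18
Reactants: 27 ε-trienyne; 18 furanoid dienyl iodide
Product: 29 (5R,8R,6′R)-5,8-epoxy-5,8-dihydro-β,ε-carotene (all-E), via alkenylalane 28 (not isolated)
Conditions: 27, Me3Al (2 equiv), Cp2ZrCl2 (20 mol%), (CH2Cl)2, rt; volatiles removed in vacuo; THF, ZnCl2 (20 mol%), Pd2(dba)3 (2.5 mol%), P(2-furyl)3 (10 mol%), then 18 (0.8 equiv) in THF/DMF, rt, dark, argon
Reagents that add atoms: trimethylaluminium, C[Al](C)C
Why: Cp2ZrCl2-catalysed methylalumination adds Me–Al syn across the terminal C13′≡C14′ bond of 27 with aluminium on the terminal carbon, giving the (E)-alkenylalane 28 that already carries C20′; after removal of excess Me3Al, transmetalation through zinc to palladium, oxidative addition of zerovalent palladium into the C15′–I bond of 18 with retention and reductive elimination forge C14′–C15′. The closest known reaction type is the Negishi one-pot carboalumination/Pd–Zn alkenyl–alkenyl cross-coupling used for all-E carotenoid polyenes. No ring is closed and no stereocentre is created; the new stereo-element is the 13′E alkene, fixed by syn carbometalation, and 15′E is carried over from the iodide. The step needs regioselective methyl delivery to C13′ (secured by the terminal alkyne), inertness of the trisubstituted ring alkenes and the polyene, and survival of the acid-labile doubly allylic C8–O bond and of C6′ (secured by stripping Me3Al, running the coupling in THF and adding 18 last).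

**Compound list**

1 | β-cyclocitral (2,6,6-trimethylcyclohex-1-ene-1-carbaldehyde) | CC1=C(C=O)C(C)(C)CCC1 | starting material
2 | β-cyclogeraniol ((2,6,6-trimethylcyclohex-1-en-1-yl)methanol) | CC1=C(CO)C(C)(C)CCC1 | intermediate
3 | [(1R,6R)-2,2,6-trimethyl-7-oxabicyclo[4.1.0]heptan-1-yl]methanol | C[C@@]12CCCC(C)(C)[C@]1(CO)O2 | intermediate
4 | (1S,6R)-2,2,6-trimethyl-7-oxabicyclo[4.1.0]heptane-1-carbaldehyde | C[C@@]12CCCC(C)(C)[C@]1(C=O)O2 | intermediate
5 | (1R,6R)-1-ethynyl-2,2,6-trimethyl-7-oxabicyclo[4.1.0]heptane | C[C@@]12CCCC(C)(C)[C@]1(C#C)O2 | intermediate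
6 | but-2-yn-1-ol | CC#CCO | starting material
7 | chlorobis(cyclopentadienyl)zirconium (E)-3-[chlorobis(cyclopentadienyl)zirconio]but-2-en-1-olate (alkenylzirconocene) | C/C(=C\CO[Zr](Cl)(C1C=CC=C1)C1C=CC=C1)[Zr](Cl)(C1C=CC=C1)C1C=CC=C1 | intermediate
8 | (E)-3-iodobut-2-en-1-ol | I/C(C)=C/CO | intermediate
9 | (2E)-3-methyl-5-[(1R,6R)-2,2,6-trimethyl-7-oxabicyclo[4.1.0]heptan-1-yl]pent-2-en-4-yn-1-ol | C[C@@]12CCCC(C)(C)[C@]1(C#C/C(C)=C/CO)O2 | intermediate
10 | bis[diethoxy(methyl)silyl] ether of allenic diol 11 | C[C@@]1(O[Si](C)(OCC)OCC)CCCC(C)(C)C1=[C@]=C([H])/C(C)=C/CO[Si](C)(OCC)OCC | intermediate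
11 | (1R)-2-[(3E)-5-hydroxy-3-methylpenta-1,3-dien-1-ylidene]-1,3,3-trimethylcyclohexan-1-ol, allene axis aS (C9 on the side of the former epoxide oxygen) | C[C@@]1(O)CCCC(C)(C)C1=[C@]=C([H])/C(C)=C/CO | intermediate
12 | (2E)-3-[(2R,7aR)-4,4,7a-trimethyl-2,4,5,6,7,7a-hexahydro-1-benzofuran-2-yl]but-2-en-1-ol | OC/C=C(\C)[C@H]1C=C2C(C)(C)CCC[C@@]2(C)O1 | intermediate
13 | (2E)-3-[(2R,7aR)-4,4,7a-trimethyl-2,4,5,6,7,7a-hexahydro-1-benzofuran-2-yl]but-2-enal | O=C/C=C(\C)[C@H]1C=C2C(C)(C)CCC[C@@]2(C)O1 | intermediate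
14 | triethyl 3-methyl-4-phosphonocrotonate (ethyl 4-(diethoxyphosphoryl)-3-methylbut-2-enoate, E/Z mixture as sold) | CCOC(=O)C=C(C)CP(=O)(OCC)OCC | starting material
15 | ethyl (2E,4E,6E)-3-methyl-7-[(2R,7aR)-4,4,7a-trimethyl-2,4,5,6,7,7a-hexahydro-1-benzofuran-2-yl]octa-2,4,6-trienoate | CCOC(=O)/C=C(C)/C=C/C=C(\C)[C@H]1C=C2C(C)(C)CCC[C@@]2(C)O1 | intermediate
16 | (2E,4E,6E)-3-methyl-7-[(2R,7aR)-4,4,7a-trimethyl-2,4,5,6,7,7a-hexahydro-1-benzofuran-2-yl]octa-2,4,6-trien-1-ol | OC/C=C(C)/C=C/C=C(\C)[C@H]1C=C2C(C)(C)CCC[C@@]2(C)O1 | intermediate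
17 | (2E,4E,6E)-3-methyl-7-[(2R,7aR)-4,4,7a-trimethyl-2,4,5,6,7,7a-hexahydro-1-benzofuran-2-yl]octa-2,4,6-trienal | O=C/C=C(C)/C=C/C=C(\C)[C@H]1C=C2C(C)(C)CCC[C@@]2(C)O1 | intermediate
18 | (2R,7aR)-2-[(2E,4E,6E,8E)-9-iodo-6-methylnona-2,4,6,8-tetraen-2-yl]-4,4,7a-trimethyl-2,4,5,6,7,7a-hexahydro-1-benzofuran | I/C=C/C=C(C)/C=C/C=C(\C)[C@H]1C=C2C(C)(C)CCC[C@@]2(C)O1 | intermediate
19 | (R)-α-ionone ((3E)-4-[(1R)-2,6,6-trimethylcyclohex-2-en-1-yl]but-3-en-2-one) | CC1=CCCC(C)(C)[C@H]1/C=C/C(C)=O | starting material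
20 | diethyl (3E)-4-[(1R)-2,6,6-trimethylcyclohex-2-en-1-yl]buta-1,3-dien-2-yl phosphate | CC1=CCCC(C)(C)[C@H]1/C=C/C(=C)OP(=O)(OCC)OCC | intermediate
21 | (6R)-6-[(1E)-but-1-en-3-yn-1-yl]-1,5,5-trimethylcyclohex-1-ene | CC1=CCCC(C)(C)[C@H]1/C=C/C#C | intermediate
22 | trans-1,2-dichloroethene | Cl/C=C/Cl | starting material
23 | ethynyltrimethylsilane | C#C[Si](C)(C)C | starting material
24 | [(3E)-4-chlorobut-3-en-1-yn-1-yl]trimethylsilane | C[Si](C)(C)C#C/C=C/Cl | intermediate
25 | dimethyl[(1E,3E)-2-methyl-4-[(1R)-2,6,6-trimethylcyclohex-2-en-1-yl]buta-1,3-dien-1-yl]alane | CC1=CCCC(C)(C)[C@H]1/C=C/C(C)=C/[Al](C)C | intermediate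
26 | trimethyl[(3E,5E,7E)-6-methyl-8-[(1R)-2,6,6-trimethylcyclohex-2-en-1-yl]octa-3,5,7-trien-1-yn-1-yl]silane | CC1=CCCC(C)(C)[C@H]1/C=C/C(C)=C/C=C/C#C[Si](C)(C)C | intermediate
27 | (6R)-1,5,5-trimethyl-6-[(1E,3E,5E)-3-methylocta-1,3,5-trien-7-yn-1-yl]cyclohex-1-ene | CC1=CCCC(C)(C)[C@H]1/C=C/C(C)=C/C=C/C#C | intermediate
28 | dimethyl[(1E,3E,5E,7E)-2,6-dimethyl-8-[(1R)-2,6,6-trimethylcyclohex-2-en-1-yl]octa-1,3,5,7-tetraen-1-yl]alane | CC1=CCCC(C)(C)[C@H]1/C=C/C(C)=C/C=C/C(C)=C/[Al](C)C | intermediate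
29 | (5R,8R,6′R)-5,8-epoxy-5,8-dihydro-β,ε-carotene (all-E) | CC1=CCCC(C)(C)[C@H]1/C=C/C(C)=C/C=C/C(C)=C/C=C/C=C(C)/C=C/C=C(\C)[C@H]1C=C2C(C)(C)CCC[C@@]2(C)O1 | target

**Step count.** Total: 18 steps. Longest linear sequence: 13 steps (steps 1–4, 6–13, 18).

**Steps most likely to fail**

Step 18 (key step). The aluminium and zinc Lewis acids present during the coupling may ionise the doubly allylic C8–O bond of 18, with loss of configuration at C8 or ring opening. Methylalumination of the conjugated trienyne may also stall or scramble polyene geometry. The fallback is a Stille coupling under neutral conditions, setting out from 27 and 17 and returning at 29. Trienyne 27 is methylaluminated as above and the alane is quenched with I2 at −30 °C to give (6R)-6-[(1E,3E,5E,7E)-8-iodo-3,7-dimethylocta-1,3,5,7-tetraen-1-yl]-1,5,5-trimethylcyclohex-1-ene F1. Trienal 17 is treated with Bu3SnCHBr2, CrCl2 and LiI in THF/DMF (Hodgson stannyl olefination) to give tributyl[(1E,3E,5E,7E)-4-methyl-8-[(2R,7aR)-4,4,7a-trimethyl-2,4,5,6,7,7a-hexahydro-1-benzofuran-2-yl]nona-1,3,5,7-tetraen-1-yl]stannane F2. F1 and F2 are then joined with Pd2(dba)3 and AsPh3 in NMP at rt in the dark to give 29.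

Step 8. Gold may re-ionise the doubly allylic C8–O bond of the product and erode the configuration at C8, and the vinylallene may divert into carbocyclisation. The fallback is an electrophilic iodocyclisation, setting out from 11 and returning at 12. Diol 11 is treated with N-iodosuccinimide in CH2Cl2 at −20 °C; 5-endo anti-iodoetherification transfers the axis to C8 in the same sense and gives (2E)-3-[(2S,7aR)-3-iodo-4,4,7a-trimethyl-2,4,5,6,7,7a-hexahydro-1-benzofuran-2-yl]but-2-en-1-ol F3. The C7 iodide is then removed with Pd(PPh3)4 and Bu3SnH in THF to give 12.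

Step 7. Hydride delivery may leak to the syn face, which after cyclisation would give the C8 epimer, and direct opening of the oxirane or over-reduction may compete. The fallback is a palladium-catalysed formate hydrogenolysis, setting out from 9 and returning at 11. Epoxide 9 is treated with Pd2(dba)3, PBu3 and HCO2NH4 in 1,4-dioxane at rt. Zerovalent palladium adds to C8 anti to the C6–O bond to give an allenylpalladium; formate decarboxylation and C–H reductive elimination with retention then give the same allene diastereomer. This fallback makes no new compound (F0).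

**Further compounds**

F1 | step 18 | (6R)-6-[(1E,3E,5E,7E)-8-iodo-3,7-dimethylocta-1,3,5,7-tetraen-1-yl]-1,5,5-trimethylcyclohex-1-ene | CC1=CCCC(C)(C)[C@H]1/C=C/C(C)=C/C=C/C(C)=C/I
F2 | step 18 | tributyl[(1E,3E,5E,7E)-4-methyl-8-[(2R,7aR)-4,4,7a-trimethyl-2,4,5,6,7,7a-hexahydro-1-benzofuran-2-yl]nona-1,3,5,7-tetraen-1-yl]stannane | CCCC[Sn](CCCC)(CCCC)/C=C/C=C(C)/C=C/C=C(\C)[C@H]1C=C2C(C)(C)CCC[C@@]2(C)O1
F3 | step 8 | (2E)-3-[(2S,7aR)-3-iodo-4,4,7a-trimethyl-2,4,5,6,7,7a-hexahydro-1-benzofuran-2-yl]but-2-en-1-ol | OC/C=C(\C)[C@H]1C([I])=C2C(C)(C)CCC[C@@]2(C)O1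
F0 | step 7 | none | none
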